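## Structural features

The target is an 18-membered macrocycle of four benzene rings joined in a loop. Ring A (catechol ring: C1 carbinol, C3 and C4 hydroxyls, C5 ether oxygen) is bound through oxygen to ring B (para-phenylene), ring B through a CH2–CH2 bridge to C1 of ring C, C2 of ring C through oxygen to ring D (meta-phenylene), and ring D through CH2–CH(OH) back to C1 of ring A. Ring C carries three contiguous substituents (C1 alkyl, C2 aryloxy, C3 hydroxyl), so the C2–O–ring D ether is flanked on both sides. The only stereocentre is the secondary benzylic carbinol; with O > ring A carbon > CH2 > H it is (S), and it has no stereogenic neighbour. The carbinol lies para to the C4 hydroxyl of ring A, so acid or hot base can ionise it (quinone methide, loss of water to a stilbene, racemisation), a hydrogenation catalyst can cleave it, and the catechol is sensitive to air. The real difficulties are the di-ortho-substituted diaryl ether at C2 of ring C, the closure of the large ring, and the fully regiocontrolled 1,2,3-pattern of ring C. The key step exploits the fact that C2–C3–C4 of ring C correspond to an aryloxyacetone and C5–C6–C1 to a β-ketoaldehyde, so the oxygen on C2 can be attached to ring D beforehand by plain O-alkylation of a simple phenol.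

## Logic of the disconnections

19 ⇒ 18. The O–CH2Ph bond on ring C and the two O–CPh2 bonds on ring A are cut. All three phenols then appear in one neutral hydrogenolysis, and 18 is neither air-sensitive nor able to form a quinone methide, because the oxygen para to the carbinol is tied into the ketal. The forward step must spare the benzylic C–OH bond.

18 ⇒ 17. The bond between the C5 oxygen of ring A and C4 of ring B is cut. It is the less hindered of the two diaryl ethers: a para-alkyl aryl bromide meets a phenol with one ortho substituent. This opens the macrocycle to an acyclic bromo-phenol. The forward step is a copper-mediated etherification under dilution that must tolerate the free secondary alcohol; ring B must keep its bromine until then and ring D must have lost its halogen.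

17 ⇒ 16 ⇒ 15. First the O–Si bond on ring A, then the carbinol C–H bond are cut, which removes the only stereocentre. The ketone of 15 has an aryl group on one side and a CH2-aryl group on the other and no stereogenic neighbour, so the forward reduction must be controlled by the catalyst alone. The silyl ether exists only to keep the ring A phenol out of the enolate coupling.

15 ⇒ 11 + 14. The CH2–ring D bond is cut, dividing the molecule into halves of similar size. The forward enolate arylation must engage the carbon–iodine bond of ring D and leave the carbon–bromine bond of ring B, and must stop after one arylation.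

14 ⇒ 13 ⇒ 12. The O–Si bond and then the two O–C bonds of the ketal are cut. A diphenylmethylene bridge can only span two neighbouring oxygens of the symmetric triol 12, and the two possible pairs are equivalent, so the one remaining hydroxyl is the future ether oxygen. The ketal does not migrate under base (a silyl group next to a free phenol would) and leaves by hydrogenolysis.

11 ⇒ 10 ⇒ 9. The O–benzyl bond is cut, and then the two C–H bonds of the ring B–ring C bridge, which returns an (E)-alkene. The bridge is carried as an alkene for two reasons:
- In 7 the ketone then has no hydrogen on its side-chain α-carbon. With a saturated 2-arylethyl ketone that carbon could attack the C3 carbonyl through a second six-membered transition state and give an isomeric phenol.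
- 7 then comes from an aldol condensation instead of a ketone enolate alkylation.

The forward reduction must saturate the C=C bond without touching either carbon–halogen bond.

9 ⇒ 4 + 7. The C4–C5 and C2–C1 bonds of ring C are cut, which removes the ring and reduces the hindered ether to an alkyl aryl ether. The forward step needs the first bond to run from the terminal carbon of 4 to the acetal carbon of 7, and the ring to close from the aryloxymethylene carbon onto the ketone, through 8.

4 ⇒ 3 ⇒ 1 + 2. The O–Si bond and then the O–CH2 bond are cut, leading to a phenol and an α-chloro ketone. The silylation must place the double bond on the methyl side, away from the aryloxy group.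

7 ⇒ 5 + 6. The C=C bond next to the ketone is cut. The forward condensation must take place at the methyl group of 6 and leave the acetal intact.

## Other disconnections considered

Alternative 1: The cut is the ring A C5–O bond to ring B, the same ether that the chosen plan closes last, but made by oxidation. The acyclic bis-phenol A2 carries a 4-hydroxy-3,5-diiodophenyl ring A and a 3,5-dichloro-4-hydroxyphenyl ring B. Tl(NO3)3 in methanol (trivalent thallium) would oxidise the diiodophenol ring, the ring B phenol oxygen would add at the iodine-bearing C5, and zinc in acetic acid would reduce the iodo-dienone to A1.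
- In its favour: the closure runs at or below room temperature without base and without metal insertion into an aryl halide; the halogens decide which ring is oxidised and where the oxygen attacks; the 4-hydroxy-5-aryloxy pattern of ring A arises directly.
- Against it here: A1 still carries an iodine at C3 of ring A that has to become a hydroxyl, and two chlorines on ring B that have to be removed. Ring A of A2 is a para-hydroxybenzyl silyl ether, and its two-electron oxidation can be diverted towards a quinone methide. Thallium is needed in stoichiometric amount, and four halogens have to be installed first.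
- Comparison: on structure the two plans are equal (same bond, same ring size). On mechanism the alternative is the better one for the base-sensitive carbinol, since no carbonate at 100 °C is involved, but it places an oxidant on the most oxidisable ring. On step economy the chosen plan is better: one hydrogenolysis follows its ring closure, against three corrective operations after A1.

Alternative 2: The cut is the O–ring D bond of the hindered ether at C2 of ring C. In A4 ring D carries a fluoride ortho to the carbonyl of a six-membered lactone that also holds the stereocentre, and ring C has a free C2 phenol. Cs2CO3 in DMF would form the phenoxide, which displaces fluoride by addition–elimination to give A3.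
- In its favour: such closures need no metal and are among the most dependable for macrocyclic diaryl ethers; the lactone activates the right carbon, protects the carbinol and stiffens the chain.
- Against it here: the nucleophile is a 2,6-disubstituted phenoxide and the electrophilic carbon is flanked as well, so the most hindered bond is made in the entropically hardest step. An ester carbonyl activates far less than a nitro group. The benzylic C–O bond of the lactone lies β to an acidic benzylic CH2 and can open by elimination under hot carbonate. The carbonyl carbon has to be excised afterwards, by decarboxylation of a di-ortho-substituted benzoic acid in the presence of the benzylic alcohol.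
- Comparison: on structure the chosen plan is better, because it makes this ether as an O-alkylation before ring C exists. On mechanism the ring-closing event of the alternative is at least the equal of a copper etherification in predictability, and it avoids the metal. On step economy the extra carbon costs steps at both ends, so the chosen plan is shorter.

Alternative 3: The cut removes both C–C bonds of the carbinol bridge, ring A–CH and ring D–CH2. A6 carries a pinacol boronate on ring A and a triflate on ring D. Vinyllithium (CH2=CHLi) would give the boron ate complex; Pd(OAc)2 with one enantiomer of MandyPhos would insert into the triflate, the aryl–palladium cation would trigger the 1,2-shift of ring A from boron to the α-carbon while ring D bonds to the β-carbon, and A5 would result. Oxidation of its C–B bond with retention would give the carbinol.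
- In its favour: one operation creates two skeletal bonds, the stereocentre and the macrocycle, and no ketone intermediate is needed.
- Against it here: this coupling is established between separate components. A ring-closing version asks the ring D palladium centre to reach the boron-bound vinyl group across an 18-membered transition state, and the level of enantio-induction there is open. Direct aryl–aryl coupling of ring A with ring D competes whenever the shift is slow. The ate complex and the triflate must coexist in one molecule.
- Comparison: on step economy the alternative is clearly better, since one step replaces the enolate arylation, the transfer hydrogenation and the etherification. On structure it sets the stereocentre in the ring-closing event, whereas the chosen plan sets it in a separate step on an acyclic ketone. On mechanism each event of the chosen plan has close analogy, while the alternative concentrates all risk in one event without analogy.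

Key step: step 4

Remark on the chemistry: 1-(3,4,5-trihydroxyphenyl)ethanone (12) is taken as a catalogue compound, and no stable atropisomers of the 18-membered ring are assumed, so the carbinol is the only stereogenic element.

## Route

Step 1
Reactants: 1 3-iodophenol; 2 chloroacetone
Product: 3 1-(3-iodophenoxy)propan-2-one
Conditions: K2CO3, KI (cat.), acetone, reflux
Reagents that add atoms: none
Why: Williamson ether synthesis: the phenoxide displaces the primary α-keto chloride (iodide catalysis), so the oxygen destined for the crowded C2 of ring C is attached to ring D without steric hindrance.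

Step 2
Reactants: 3 1-(3-iodophenoxy)propan-2-one
Product: 4 trimethyl{[3-(3-iodophenoxy)prop-1-en-2-yl]oxy}silane
Conditions: LiN(iPr)2 (LDA), Me3SiCl present from the start, THF, −78 °C; pentane/Et3N, filtration, used crude
Reagents that add atoms: chlorotrimethylsilane, C[Si](C)(C)Cl
Why: Kinetic enolisation with in-situ silyl trapping: the hindered amide should remove a proton from the open methyl group faster than from the oxygen-bearing methylene, and immediate O-silylation prevents equilibration to the more stable internal enolate, which fixes the future C4 as the nucleophilic carbon.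

Step 3
Reactants: 5 4-bromobenzaldehyde; 6 4,4-dimethoxybutan-2-one
Product: 7 (1E)-1-(4-bromophenyl)-5,5-dimethoxypent-1-en-3-one
Conditions: NaOH (cat.), MeOH, 0 → 20 °C
Reagents that add atoms: none
Why: Claisen–Schmidt condensation: the aldehyde cannot enolise, the methyl group of 6 reacts in preference to the hindered methylene, E1cB dehydration gives the (E)-enone, and the acetal is inert to base.

Step 4
Reactants: 4 trimethyl{[3-(3-iodophenoxy)prop-1-en-2-yl]oxy}silane; 7 (1E)-1-(4-bromophenyl)-5,5-dimethoxypent-1-en-3-one
Product: 9 3-[(E)-2-(4-bromophenyl)ethenyl]-2-(3-iodophenoxy)phenol, via open-chain methoxy diketone 8 (not isolated)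
Conditions: TiCl4, CH2Cl2, −78 °C; cold aq. NaHCO3 quench; crude 8, K2CO3, MeOH, 20 → 60 °C
Reagents that add atoms: none
Why: Proposed new method: TiCl4 ionises the dimethyl acetal of 7 to a β-keto oxocarbenium ion, to which the terminal carbon of 4 adds in a Mukaiyama-type aldol addition (C4–C5) with loss of Me3SiCl to give 8; in carbonate/methanol the C2–H of 8, flanked by the C3 carbonyl and the aryloxy oxygen and therefore the most acidic enolisable position, forms the enolate that adds to the C1 carbonyl (C2–C1), and E1cB loss of water and of methanol followed by tautomerisation of the cyclohexadienone gives phenol 9, aromatisation making the sequence irreversible. The closest known reaction types are the TiCl4-mediated formal [3+3] cyclocondensation of 1,3-bis(silyloxy)-1,3-dienes with β-ketoacetals to 6-substituted salicylates for the first bond, and the base-induced aldol cycloaromatisation of pent-2-ene-1,5-diones (the ring-opened form of 2-alkylpyrylium salts) to phenols for the second; new here is a mono-silyl enol ether whose second nucleophilic carbon is not pre-activated and bears an aryloxy group. Ring C closes in a 6-(enolendo)-exo-trig aldol. No stereocentre is created, since C5 of 8 is racemic and becomes sp2. Three selectivities are needed: the first bond must start at the terminal carbon, which the regiodefined enol silane secures; it must go to the acetal carbon, which is secured because the oxocarbenium ion is far more electrophilic at −78 °C than the enone β-carbon or the ketone; and the ring must close from C2 onto C1, which is secured because the styryl ketone of 7 has no hydrogen on its side-chain α-carbon, so no other enolate of 8 can reach a carbonyl group through a six-membered ring. Methanol lost early from 8 gives enediones that can re-add methoxide in this medium and return to the productive path.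

Step 5
Reactants: 9 3-[(E)-2-(4-bromophenyl)ethenyl]-2-(3-iodophenoxy)phenol
Product: 10 3-[2-(4-bromophenyl)ethyl]-2-(3-iodophenoxy)phenol
Conditions: TsNHNH2, NaOAc, THF/H2O, reflux
Reagents that add atoms: none
Why: Diimide reduction: diazene from the sulfonyl hydrazide transfers two hydrogens to the non-polar C=C bond through a cyclic six-membered transition state and cannot insert into the carbon–iodine or carbon–bromine bonds that a metal hydrogenation catalyst would attack.

Step 6
Reactants: 10 3-[2-(4-bromophenyl)ethyl]-2-(3-iodophenoxy)phenol
Product: 11 1-(benzyloxy)-3-[2-(4-bromophenyl)ethyl]-2-(3-iodophenoxy)benzene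
Conditions: BnBr, K2CO3, DMF, 40 °C
Reagents that add atoms: benzyl bromide, BrCc1ccccc1
Why: Williamson benzylation: the ring C phenoxide is hindered but benzyl bromide is an unencumbered electrophile; the ether keeps this phenol out of the two metal-mediated couplings and leaves in the final hydrogenolysis.

Step 7
Reactants: 12 1-(3,4,5-trihydroxyphenyl)ethanone
Product: 13 1-(7-hydroxy-2,2-diphenyl-1,3-benzodioxol-5-yl)ethanone
Conditions: Ph2CCl2, K2CO3, MeCN, 20 → 60 °C
Reagents that add atoms: dichlorodiphenylmethane, ClC(Cl)(c1ccccc1)c1ccccc1
Why: Ketal formation by double O-alkylation, as used for gallate esters: only two neighbouring oxygens can be bridged and the two possible pairs are equivalent by symmetry, so one defined phenol remains free.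

Step 8
Reactants: 13 1-(7-hydroxy-2,2-diphenyl-1,3-benzodioxol-5-yl)ethanone
Product: 14 1-{2,2-diphenyl-7-[(triisopropylsilyl)oxy]-1,3-benzodioxol-5-yl}ethanone
Conditions: iPr3SiCl, imidazole, DMF, 20 °C
Reagents that add atoms: chlorotri(propan-2-yl)silane, CC(C)[Si](Cl)(C(C)C)C(C)C
Why: Silylation of the phenol: the bulky silyl ether should survive phosphate base at 80 °C and is removed by fluoride without touching ketal, benzyl ether or carbinol.

Step 9
Reactants: 11 1-(benzyloxy)-3-[2-(4-bromophenyl)ethyl]-2-(3-iodophenoxy)benzene; 14 1-{2,2-diphenyl-7-[(triisopropylsilyl)oxy]-1,3-benzodioxol-5-yl}ethanone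
Product: 15 2-(3-{2-(benzyloxy)-6-[2-(4-bromophenyl)ethyl]phenoxy}phenyl)-1-{2,2-diphenyl-7-[(triisopropylsilyl)oxy]-1,3-benzodioxol-5-yl}ethanone
Conditions: Pd(OAc)2 (5 mol%), Xantphos, K3PO4, toluene, 80 °C; 1.1 equiv of 14
Reagents that add atoms: none
Why: Palladium-catalysed ketone α-arylation: zerovalent palladium inserts into the carbon–iodine bond of ring D much faster than into the carbon–bromine bond of ring B, the potassium enolate of 14 displaces iodide on palladium, and reductive elimination forms the CH2–ring D bond. The wide-bite-angle ligand and the limited amount of enolate favour a single arylation.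

Step 10
Reactants: 15 2-(3-{2-(benzyloxy)-6-[2-(4-bromophenyl)ethyl]phenoxy}phenyl)-1-{2,2-diphenyl-7-[(triisopropylsilyl)oxy]-1,3-benzodioxol-5-yl}ethanone
Product: 16 (1S)-2-(3-{2-(benzyloxy)-6-[2-(4-bromophenyl)ethyl]phenoxy}phenyl)-1-{2,2-diphenyl-7-[(triisopropylsilyl)oxy]-1,3-benzodioxol-5-yl}ethan-1-ol
Conditions: RuCl[(S,S)-TsDPEN](p-cymene) (2 mol%), HCO2H/Et3N 5:2, DMF, 40 °C
Reagents that add atoms: none
Why: Noyori–Ikariya asymmetric transfer hydrogenation: the divalent ruthenium hydride and the ligand N–H deliver H−/H+ through a six-membered outer-sphere transition state in which ring A is held by a CH/π contact with the cymene ligand. The (S,S) catalyst thereby adds hydride to the Re face and should give the (S)-alcohol, in the same sense as acetophenone, because the aryl group outranks the CH2-aryl group as it outranks methyl. Loss of CO2 makes the reduction irreversible for this electron-rich ketone.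

Step 11
Reactants: 16 (1S)-2-(3-{2-(benzyloxy)-6-[2-(4-bromophenyl)ethyl]phenoxy}phenyl)-1-{2,2-diphenyl-7-[(triisopropylsilyl)oxy]-1,3-benzodioxol-5-yl}ethan-1-ol
Product: 17 6-[(1S)-2-(3-{2-(benzyloxy)-6-[2-(4-bromophenyl)ethyl]phenoxy}phenyl)-1-hydroxyethyl]-2,2-diphenyl-1,3-benzodioxol-4-ol
Conditions: Bu4NF, AcOH, THF, 0 °C
Reagents that add atoms: none
Why: Fluoride cleavage of the aryl silyl ether (strong Si–F bond, phenoxide leaving group); the acetic acid buffer keeps the medium near neutral, so the carbinol stereocentre is not at risk.

Step 12
Reactants: 17 6-[(1S)-2-(3-{2-(benzyloxy)-6-[2-(4-bromophenyl)ethyl]phenoxy}phenyl)-1-hydroxyethyl]-2,2-diphenyl-1,3-benzodioxol-4-ol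
Product: 18 (S)-configured 18-membered macrocycle: skeleton of 19 with free carbinol; ring C hydroxyl as benzyl ether; C3 and C4 oxygens of ring A as diphenylmethylene ketal
Conditions: CuI (30 mol%), N,N-dimethylglycine·HCl, Cs2CO3, 1,4-dioxane, 100 °C, 2 mM, slow addition
Reagents that add atoms: none
Why: Intramolecular Ullmann-type etherification, a standard closure for macrocyclic diaryl ethers: the monovalent copper phenoxide, kept soluble and reactive by the amino acid ligand, couples with the unhindered aryl bromide of ring B, and high dilution favours the 18-membered ring over oligomers. Carbonate deprotonates the phenol but not the secondary alcohol, and the phenoxide is meta to the carbinol, so no quinone methide can form.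

Step 13
Reactants: 18 (S)-configured macrocyclic benzyl ether/diphenylmethylene ketal
Product: 19 CNP0333307.1 (S)
Conditions: H2 (1 atm), Pd/C, EtOAc/MeOH, 20 °C, exclusion of air on work-up
Reagents that add atoms: none
Why: Catalytic hydrogenolysis cleaves the benzylic C–O bonds of the benzyl ether and of the diphenylmethylene ketal (as toluene and diphenylmethane). A secondary benzylic alcohol reacts much more slowly in neutral, acid-free medium, as in the debenzylation of benzyl-protected flavan-3-ols, so the stereocentre should be retained.

## Compound list

1 | 3-iodophenol | Oc1cccc(I)c1 | starting material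
2 | chloroacetone | CC(=O)CCl | starting material
3 | 1-(3-iodophenoxy)propan-2-one | CC(=O)COc1cccc(I)c1 | intermediate
4 | trimethyl{[3-(3-iodophenoxy)prop-1-en-2-yl]oxy}silane | C=C(O[Si](C)(C)C)COc1cccc(I)c1 | intermediate
5 | 4-bromobenzaldehyde | O=Cc1ccc(Br)cc1 | starting material
6 | 4,4-dimethoxybutan-2-one | COC(OC)CC(C)=O | starting material
7 | (1E)-1-(4-bromophenyl)-5,5-dimethoxypent-1-en-3-one | COC(OC)CC(=O)/C=C/c1ccc(Br)cc1 | intermediate
8 | (1E)-1-(4-bromophenyl)-8-(3-iodophenoxy)-5-methoxyoct-1-ene-3,7-dione (racemic, not isolated) | COC(CC(=O)COc1cccc(I)c1)CC(=O)/C=C/c1ccc(Br)cc1 | intermediate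
9 | 3-[(E)-2-(4-bromophenyl)ethenyl]-2-(3-iodophenoxy)phenol | Oc1cccc(/C=C/c2ccc(Br)cc2)c1Oc1cccc(I)c1 | intermediate
10 | 3-[2-(4-bromophenyl)ethyl]-2-(3-iodophenoxy)phenol | Oc1cccc(CCc2ccc(Br)cc2)c1Oc1cccc(I)c1 | intermediate
11 | 1-(benzyloxy)-3-[2-(4-bromophenyl)ethyl]-2-(3-iodophenoxy)benzene | Brc1ccc(CCc2cccc(OCc3ccccc3)c2Oc2cccc(I)c2)cc1 | intermediate
12 | 1-(3,4,5-trihydroxyphenyl)ethanone | CC(=O)c1cc(O)c(O)c(O)c1 | starting material
13 | 1-(7-hydroxy-2,2-diphenyl-1,3-benzodioxol-5-yl)ethanone | CC(=O)c1cc(O)c2OC(c3ccccc3)(c3ccccc3)Oc2c1 | intermediate
14 | 1-{2,2-diphenyl-7-[(triisopropylsilyl)oxy]-1,3-benzodioxol-5-yl}ethanone | CC(=O)c1cc(O[Si](C(C)C)(C(C)C)C(C)C)c2OC(c3ccccc3)(c3ccccc3)Oc2c1 | intermediate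
15 | 2-(3-{2-(benzyloxy)-6-[2-(4-bromophenyl)ethyl]phenoxy}phenyl)-1-{2,2-diphenyl-7-[(triisopropylsilyl)oxy]-1,3-benzodioxol-5-yl}ethanone | O=C(Cc1cccc(Oc2c(OCc3ccccc3)cccc2CCc2ccc(Br)cc2)c1)c1cc(O[Si](C(C)C)(C(C)C)C(C)C)c2OC(c3ccccc3)(c3ccccc3)Oc2c1 | intermediate
16 | (1S)-2-(3-{2-(benzyloxy)-6-[2-(4-bromophenyl)ethyl]phenoxy}phenyl)-1-{2,2-diphenyl-7-[(triisopropylsilyl)oxy]-1,3-benzodioxol-5-yl}ethan-1-ol | O[C@@H](Cc1cccc(Oc2c(OCc3ccccc3)cccc2CCc2ccc(Br)cc2)c1)c1cc(O[Si](C(C)C)(C(C)C)C(C)C)c2OC(c3ccccc3)(c3ccccc3)Oc2c1 | intermediate
17 | 6-[(1S)-2-(3-{2-(benzyloxy)-6-[2-(4-bromophenyl)ethyl]phenoxy}phenyl)-1-hydroxyethyl]-2,2-diphenyl-1,3-benzodioxol-4-ol | O[C@@H](Cc1cccc(Oc2c(OCc3ccccc3)cccc2CCc2ccc(Br)cc2)c1)c1cc(O)c2OC(c3ccccc3)(c3ccccc3)Oc2c1 | intermediate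
18 | (S)-configured 18-membered macrocycle: skeleton of 19 with free carbinol, ring C hydroxyl as benzyl ether, C3 and C4 oxygens of ring A as diphenylmethylene ketal | O[C@H]1Cc2cccc(c2)Oc2c(OCc3ccccc3)cccc2CCc2ccc(cc2)Oc2cc1cc1OC(c3ccccc3)(c3ccccc3)Oc21 | intermediate
19 | CNP0333307.1, (S)-configured macrocycle with ring A 3,4-diol, ring C 3-ol and free carbinol | Oc1cc2cc(c1O)Oc1ccc(cc1)CCc1cccc(O)c1Oc1cccc(c1)C[C@@H]2O | target

## Step count and least certain steps

Total step count: 13. Longest linear sequence: 10 steps (steps 1, 2, 4, 5, 6, 9, 10, 11, 12, 13).

Step 4 (key step, the one labelled as a new method). Three things may go wrong. The enol silane may add in conjugate fashion to the enone, or lose its silyl group before the C–C bond forms. After the first bond, early loss of methanol may give (E)-enediones, or O-cyclisation may give a pyran, and these may close only slowly. Under base, intermolecular Michael addition may compete with the unimolecular aldol closure. Fallback by known chemistry, from 1 to 10: nucleophilic aromatic substitution of 1 on purchasable 2-fluoro-3-methoxybenzaldehyde (K2CO3, DMF, 120 °C; the formyl group activates the fluoride) would give 2-(3-iodophenoxy)-3-methoxybenzaldehyde F1. Wittig olefination with purchasable (4-bromobenzyl)triphenylphosphonium bromide and KOtBu would give 1-[2-(4-bromophenyl)ethenyl]-2-(3-iodophenoxy)-3-methoxybenzene F2 as an E/Z mixture. Diimide reduction under the conditions of step 5 would give 1-[2-(4-bromophenyl)ethyl]-2-(3-iodophenoxy)-3-methoxybenzene F3, and BBr3 in CH2Cl2 would cleave the methyl ether to give 10.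

Step 2. Regiocontrol in the enolisation may be lost: the aryloxy group acidifies the methylene protons, and the lithium enolate may equilibrate before it is trapped. The internal enol silane would lead in step 4 to an isomeric arene. Fallback from 1 to 4 with the double bond position fixed by construction: O-alkylation of 1 with 2-chloro-N-methoxy-N-methylacetamide (K2CO3, DMF) would give 2-(3-iodophenoxy)-N-methoxy-N-methylacetamide F4. Addition of Me3SiCH2MgCl would give 1-(3-iodophenoxy)-3-(trimethylsilyl)propan-2-one F5. Heating F5 neat would move silicon from carbon to oxygen (Brook-type 1,3-shift of a β-ketosilane) and give 4 only.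

Step 9. Discrimination between the two carbon–halogen bonds may fade once the iodide is nearly consumed (oligomers), the more acidic product may be arylated a second time, or the base may cleave the silyl ether. Fallback with reversed polarity, from 11 and 14 to 15: iodine–magnesium exchange on 11 with iPrMgCl·LiCl at −20 °C (the bromide does not exchange) and quenching with 2-isopropoxy-4,4,5,5-tetramethyl-1,3,2-dioxaborolane would give 2-(3-{2-(benzyloxy)-6-[2-(4-bromophenyl)ethyl]phenoxy}phenyl)-4,4,5,5-tetramethyl-1,3,2-dioxaborolane F6. α-Bromination of 14 with phenyltrimethylammonium tribromide would give 2-bromo-1-{2,2-diphenyl-7-[(triisopropylsilyl)oxy]-1,3-benzodioxol-5-yl}ethanone F7. Suzuki–Miyaura coupling of F6 with F7 at 20 °C (Pd(OAc)2, tri(1-naphthyl)phosphine, K3PO4, THF/H2O) would give 15, because the sp3 carbon–bromine bond next to the carbonyl reacts far faster than the aryl bromide.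

Step 12. Intermolecular etherification may outrun ring closure, turnover may be slow at high dilution, or the bromine may be lost reductively. Fallback from 17 to 18 by oxidative coupling: Miyaura borylation of 17 (PdCl2(dppf), bis(pinacolato)diboron, KOAc, dioxane, 80 °C) would give 6-{(1S)-2-[3-(2-(benzyloxy)-6-{2-[4-(4,4,5,5-tetramethyl-1,3,2-dioxaborolan-2-yl)phenyl]ethyl}phenoxy)phenyl]-1-hydroxyethyl}-2,2-diphenyl-1,3-benzodioxol-4-ol F8. Chan–Lam etherification (Cu(OAc)2, divalent copper, pyridine, 4 Å sieves, air, CH2Cl2, 20 °C, dilute) would close the ring to 18 at room temperature.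

Step 13. Once the phenols are free, hydrogenolysis may continue at the benzylic C–OH bond, which the para oxygen activates, and the catechol may be oxidised on work-up. Fallback from 18 to 19 with the carbinol shielded: silylation of 18 (tBuMe2SiOTf, 2,6-lutidine) would give the tert-butyldimethylsilyl ether of 18 F9. Hydrogenolysis as in step 13 would give the tert-butyldimethylsilyl ether of 19 F10, the bulky silyl ether hindering adsorption and cleavage of the benzylic C–O bond. HF·pyridine buffered with pyridine in THF at 0 °C would then give 19.

## Further compounds

F1 | step 4 | 2-(3-iodophenoxy)-3-methoxybenzaldehyde | COc1cccc(C=O)c1Oc1cccc(I)c1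
F2 | step 4 | 1-[2-(4-bromophenyl)ethenyl]-2-(3-iodophenoxy)-3-methoxybenzene (E/Z mixture) | COc1cccc(C=Cc2ccc(Br)cc2)c1Oc1cccc(I)c1
F3 | step 4 | 1-[2-(4-bromophenyl)ethyl]-2-(3-iodophenoxy)-3-methoxybenzene | COc1cccc(CCc2ccc(Br)cc2)c1Oc1cccc(I)c1
F4 | step 2 | 2-(3-iodophenoxy)-N-methoxy-N-methylacetamide | CON(C)C(=O)COc1cccc(I)c1
F5 | step 2 | 1-(3-iodophenoxy)-3-(trimethylsilyl)propan-2-one | C[Si](C)(C)CC(=O)COc1cccc(I)c1
F6 | step 9 | 2-(3-{2-(benzyloxy)-6-[2-(4-bromophenyl)ethyl]phenoxy}phenyl)-4,4,5,5-tetramethyl-1,3,2-dioxaborolane | CC1(C)OB(OC1(C)C)c1cccc(Oc2c(OCc3ccccc3)cccc2CCc2ccc(Br)cc2)c1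
F7 | step 9 | 2-bromo-1-{2,2-diphenyl-7-[(triisopropylsilyl)oxy]-1,3-benzodioxol-5-yl}ethanone | BrCC(=O)c1cc(O[Si](C(C)C)(C(C)C)C(C)C)c2OC(c3ccccc3)(c3ccccc3)Oc2c1
F8 | step 12 | 6-{(1S)-2-[3-(2-(benzyloxy)-6-{2-[4-(4,4,5,5-tetramethyl-1,3,2-dioxaborolan-2-yl)phenyl]ethyl}phenoxy)phenyl]-1-hydroxyethyl}-2,2-diphenyl-1,3-benzodioxol-4-ol | O[C@@H](Cc1cccc(Oc2c(OCc3ccccc3)cccc2CCc2ccc(cc2)B2OC(C)(C)C(C)(C)O2)c1)c1cc(O)c2OC(c3ccccc3)(c3ccccc3)Oc2c1
F9 | step 13 | tert-butyldimethylsilyl ether of 18 at the (S)-carbinol | CC(C)(C)[Si](C)(C)O[C@H]1Cc2cccc(c2)Oc2c(OCc3ccccc3)cccc2CCc2ccc(cc2)Oc2cc1cc1OC(c3ccccc3)(c3ccccc3)Oc21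
F10 | step 13 | tert-butyldimethylsilyl ether of 19 at the (S)-carbinol | CC(C)(C)[Si](C)(C)O[C@H]1Cc2cccc(c2)Oc2c(O)cccc2CCc2ccc(cc2)Oc2cc1cc(O)c2O
A1 | alternative 1 | (S)-macrocyclic iodo dichloro diaryl ether: ring A 4-hydroxy-3-iodo, ring B dichloro, ring C triisopropylsilyl ether, carbinol tert-butyldimethylsilyl ether | Ic1cc2cc(c1O)Oc1c(Cl)cc(cc1Cl)CCc1cccc(O[Si](C(C)C)(C(C)C)C(C)C)c1Oc1cccc(c1)C[C@@H]2O[Si](C)(C)C(C)(C)C
A2 | alternative 1 | (S)-acyclic bis-phenol: ring A 4-hydroxy-3,5-diiodophenyl, ring B 3,5-dichloro-4-hydroxyphenyl, same silyl ethers as A1 | Oc1c(I)cc(cc1I)[C@@H](O[Si](C)(C)C(C)(C)C)Cc1cccc(c1)Oc1c(O[Si](C(C)C)(C(C)C)C(C)C)cccc1CCc1cc(Cl)c(O)c(Cl)c1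
A3 | alternative 2 | (S)-macrocycle with a six-membered lactone fused to ring D, three benzyl ethers | c1ccccc1COc1cc2cc(c1OCc1ccccc1)Oc1ccc(cc1)CCc1cccc(OCc3ccccc3)c1Oc1cccc3C[C@@H]2OC(=O)c13
A4 | alternative 2 | (S)-acyclic 8-fluoro-3-aryl-isochroman-1-one with free C2 phenol on ring C, three benzyl ethers | O=C1O[C@@H](Cc2cccc(F)c12)c1cc(OCc2ccccc2)c(OCc2ccccc2)c(c1)Oc1ccc(cc1)CCc1cccc(OCc2ccccc2)c1O
A5 | alternative 3 | (S)-macrocyclic secondary pinacol boronate, three benzyl ethers | c1ccccc1COc1cc2cc(c1OCc1ccccc1)Oc1ccc(cc1)CCc1cccc(OCc3ccccc3)c1Oc1cccc(c1)C[C@@H]2B1OC(C)(C)C(C)(C)O1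
A6 | alternative 3 | acyclic ring A pinacol boronate with ring D triflate, three benzyl ethers | CC1(C)OB(OC1(C)C)c1cc(OCc2ccccc2)c(OCc2ccccc2)c(c1)Oc1ccc(cc1)CCc1cccc(OCc2ccccc2)c1Oc1cccc(OS(=O)(=O)C(F)(F)F)c1
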